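I chose not to reckon the whole course of these flasks, but to take one level from the two earlier runs and reckon the departure from it.

| setting | ochre | green | Thursday's | Friday's | Saturday's |
|---|---|---|---|---|---|
| E | 0.12 M | 0.12 M | 0.12 M | 0.12 M | 0.12 M |
| L | 44 mM (held) | 44 mM (held) | 44 mM (held) | 44 mM (held) | 44 mM (held) |
| X | 0.26 mol% | 0.78 mol% | 0.2 mol% | 0.3 mol% | 0.5 mol% |
| remark | run made earlier | run made earlier |  |  |  |
| time |  |  | 40 h | 40 h | 40 h |

| run | time / h | G / % | J / % | E / % |
|---|---|---|---|---|
| ochre | 5.00 | 23.5 | 27.1 | 50.8 |
| ochre | 15.0 | 26.5 | 48.4 | 24.1 |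
| ochre | 25.0 | 26.3 | 51.0 | 22.7 |
| ochre | 40.0 | 25.4 | 51.9 | 22.8 |
| green | 3.00 | 15.5 | 22.9 | 65.0 |
| green | 8.00 | 23.7 | 44.7 | 32.7 |
| green | 15.0 | 24.9 | 52.7 | 23.5 |
| green | 40.0 | 26.5 | 53.7 | 19.9 |

(readings scatter by 1 percentage point)

- share of G in all that became G or J for Thursday's, Friday's, Saturday's, in this order
- the shape of the row from first to last (falls all the way / rises all the way / rises, then falls / hardly changes / falls, then rises)

- at the start none of L is in solution
- the share counts what is present at the end, not what went on to other products
- "hardly changes" means that all values lie within two and a half points (for a concentration: within two and a half percent of the largest)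

With catalyst X present, E and gas L gave G and J, and the quantity asked is the share [G]/([G]+[J]). Early on, the share stood higher than late: it was 46.4 % in the ochre run at 5.00 h and 40.4 % in the green run at 3.00 h, which looks like kinetic control. Late in both runs, the ratio looked like thermodynamic control. At 40.0 h the ochre run gave 32.9 %, and the green run, with 3.00 times the X charged, gave 33.0 %. A catalyst changes how fast an equilibrium ratio is reached, not the ratio, so the loading should matter through the approach to that level. I called the mean of these two last shares the end share, s, 33.0 %.

The correction came next. Counting X as lasting, I took loading times hours as the measure of catalyst work. On that measure Thursday's flask, with the lowest loading, came to 1.23 times the work of the ochre run at 25.0 h. At that reading the ochre share stood 1.1 percentage points above s, against a scatter of 1 point in each reading. I gave Thursday's flask that excess, 34.1 %, and left Friday's and Saturday's at s, a row that hardly changes.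

The forecast gave 33.5 %, 33 % and 33 %, hardly changes, with a first point lower than mine, and it noted that “Both runs level off at the same composition”.

The flasks gave 33.7 %, 32.4 % and 31.8 %: hardly changes.

    E + Q ⇌ J (K = 56.0 L mol⁻¹, k = 0.130 L mol⁻¹ h⁻¹)
    G + X ⇌ J + X, rate k2*[X]*[G] forward; the back reaction follows from the equilibrium constant (k = 2900 L mol⁻¹ h⁻¹)
    G → Z (k = 5.10 × 10⁻⁴ h⁻¹)
    L ⇌ Q, rate k4*(csat - [Q]) (kL = 0.760 h⁻¹)
    X → D (k = 0.120 h⁻¹)
    E + Q ⇌ G (K = 26.0 L mol⁻¹, k = 12.0 L mol⁻¹ h⁻¹)

In Thursday's flask, E was used 92 times faster by E + Q into G than by E + Q into J, Q being the dissolved L and each forward rate taken alone, at 40.0 h; by then X, which interconverts G and J, was down to 0.823 % of the catalyst charged, with D at 99.2 %. Against s, itself a reading, Thursday's share stood 0.70 points above, and Saturday's, with X also at 0.823 % of its charge at 40.0 h, stood 1.2 points below.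

The readings are simulated for substances that don't exist; scatter was added.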